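Structural features

The target is a 2-arylbenzofuran: a furan (O1, C2, C3) fused through C3a–C7a to benzo ring A, with ring B (4-hydroxy-2-methoxyphenyl) bonded to C2 and a formyl group on C3. Ring A carries a hydroxyl on C4, a 3-hydroxy-3-methylbutyl chain on C5, a methoxy group on C6 and its only hydrogen on C7, so C3a sits between two oxygen-bearing carbons (C4 and C7a). There is no stereocentre; the problem is one of regiochemistry and chemoselectivity. The fragile points are the C4 phenol next to a chain whose tertiary carbinol ionises under acid (closure to a 2,2-dimethylchroman or dehydration), the aldehyde, and an electron-rich nucleus in which C7 and ring B are as open to electrophiles and oxidants as C3. The real difficulty is twofold: the two ring-A oxygens flanking C3a must be told apart, because one becomes O1 and the other stays as the C4 hydroxyl, and a single carbon must be placed on C3 and nowhere else. The key step uses the 1,3-relationship of O1 and the formyl carbon across the C2=C3 bond: a one-carbon acetal group parked on the C7a oxygen can be passed to C3 in the same event that joins O1 to C2.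

Logic of the disconnections

15 to 14: the three O–Si bonds are cut last. Fluoride removes all silyl groups under non-acidic conditions, which protects the C4 hydroxyl/tertiary carbinol pair from cyclisation. The demand is that two aryl silyl ethers and one tertiary silyl ether fall in one operation.

14 to 13: no skeletal bond is cut; the formyl group is traced back to a methoxymethyl group on C3. The gain is that the C3 carbon no longer has to be introduced by electrophilic formylation. The forward step must abstract hydride from the C3 methylene only.

13 to 12: O1–C2 and C3–CH2 are cut together. This opens the furan to a diarylalkyne and returns the one-carbon unit to the C7a oxygen as an acetal. It removes a ring and reduces the regiochemical problem to the question of which oxygen carries the acetal. The forward step must let only that oxygen cyclise productively.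

12 to 9 and 11: the bond between the alkyne and ring B is cut. This splits the molecule into a ring-A alkyne and a simple ring-B halide. The forward coupling must cope with an electron-rich, ortho-substituted bromide and a hindered alkyne.

11 to 10: one O–Si bond; the ring-B phenol is masked with the same silyl group as the C4 oxygen so that both leave together at the end.

9 to 8: the terminal alkyne carbon is removed, leaving an aldehyde carbon on the future C3a. The homologation must tolerate an aryl silyl ether ortho to the carbonyl, which argues for aprotic, cold conditions.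

8 to 7 to 6: the O–Si bond on the future C4 oxygen and the O–CH2 bond of the acetal are cut in turn. In 6 the two phenols differ only in their neighbours (chain versus hydrogen). The forward acetalisation must therefore pick the unhindered phenol, and this choice fixes which oxygen becomes O1.

6 to 5 to 4 and 2: the ring C5–chain bond is cut at the alkene oxidation level. The alkene partner has no hydrogen on its carbinol carbon, so the coupling can give only one alkene, which is then saturated. The hydrogenation must spare the aldehyde.

4 to 3: the C–I bond. Because 3 is symmetric, the two open ring positions are equivalent and mono-iodination has no regiochemical question; the forward step only has to stop at one iodine.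

2 to 1: one O–Si bond. Capping the tertiary hydroxyl before the chain is attached removes a nucleophile and an ionisable group from every later intermediate at the cost of one short branch step.

Other disconnections considered

Alternative 1: The cut runs through ring A (C7–C7a, C3a–C4, C4–C5, C6–C7), leaving a trisubstituted furan and a two-carbon ynol ether. Forward, the furyl diazo ketone A2 is irradiated with the methoxyalkyne A3 and then heated. Wolff rearrangement gives a ketene on the furan carbon that becomes C7a. A (2+2) cycloaddition with A3, four-electron ring opening and six-electron closure onto the free furan position (the future C3a), then tautomerisation, would deliver phenol A1.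
- In its favour: four ring-A bonds form in one operation. The polarity of A3 places methoxy on C6 and the chain on C5. The C4 hydroxyl is born free and is the only free phenol, so the two ring-A oxygens never need differentiating; on this point it is better than the chosen plan. The formyl carbon is carried as an acetal from the start, so C3 is as secure as in the chosen plan (equal).
- Against it here: A2 needs a 2-aryl-3-formyl-5-acylfuran plus diazo transfer, and A3 is a hydrolytically sensitive ynol ether. The closure must break furan aromaticity. Unmasking the aldehyde of A1 needs aqueous acid while the C4 hydroxyl is free and a tertiary oxygen sits on the C5 chain, which is the combination that invites chroman formation. The benzyl ether then has to be hydrogenolysed beside an aryl aldehyde.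
- Comparison: on structure it solves the oxygen-differentiation problem more cleanly; on mechanism both rely on well-understood pericyclic or π-acid pathways; on step economy the two partners together would need more steps than the whole chosen sequence, and the endgame is less safe.

Alternative 2: The cut is O1–C7a and C3–C3a, with ring A as an aryne and O1, C2, C3 drawn from a β-keto ester ylide. Forward, CsF releases the aryne from silyl triflate A5. The ketone enolate oxygen of iodonium ylide A6 adds to C7a, the aryne carbon remote from the C4 benzyloxy group. The C3a anion then closes on the ylide carbon with loss of the iodine leaving group, giving benzofuran ester A4.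
- In its favour: the furan is made in one step from two fragments. Regiocontrol by a 3-alkoxyaryne is as dependable as the acetal-only migration of the chosen plan (equal on mechanism). The C3 carbon is installed unambiguously (equal).
- Against it here: A5 is a hexasubstituted benzene whose preparation (silyl group and triflate between and beside oxygens, plus the chain) would be longer than the whole ring-A sequence chosen. Fluoride at the aryne stage threatens the tertiary silyl ether. C3 arrives at the carboxylate level and needs reduction and re-oxidation. Two benzyl ethers must be hydrogenolysed in the presence of the benzofuran and, later, the aldehyde.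
- Comparison: on structure A4 is over-oxidised at C3 and over-protected; on step economy at least four steps follow the key step against two in the chosen plan.

Alternative 3: The cut is C2–C3. Forward, Rh2(OAc)4 (divalent rhodium) turns aryldiazoacetate A8 into a carbenoid at the future C3. This inserts into the benzylic C–H of the ring-B benzyl ether on the C7a oxygen and closes the cis-2,3-dihydrobenzofuran A7.
- In its favour: the C–H bond is activated three ways (benzylic, α to oxygen, on an electron-rich arene), so the insertion is mechanistically well matched. Conditions are mild, and there is no competition among oxygen nucleophiles for an alkyne; on that point it is better than the chosen plan. The ester carbon fixes the C3 substituent (equal).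
- Against it here: two stereocentres are made only to be erased by dehydrogenation. The ester then needs two redox steps, so four steps follow the key step. The carbenoid, flanked by two ortho oxygens, could instead insert into an isopropyl C–H of the neighbouring silyl group or form an oxonium ylide at the ether oxygen. The ring-B benzyl halide needed to make A8 is a quinone-methide precursor and hard to handle. The two ring-A oxygens still have to be differentiated (equal burden to the chosen plan).
- Comparison: on structure it builds stereochemistry the target does not have; on step economy it is longer before and after the key step.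

Key step: step 10

Remark on the chemistry: the skeletons of 12 and 13 map atom for atom onto the target and need no correction. The one design change is that the tertiary hydroxyl is carried as a triethylsilyl ether from the Heck partner onward. Positions are numbered as in benzofuran, ring A being the benzo ring and ring B the 2-aryl group.

Step 1
Reactants: 1 2-methylbut-3-en-2-ol
Product: 2 triethyl[(2-methylbut-3-en-2-yl)oxy]silane
Conditions: TESOTf, 2,6-lutidine, CH2Cl2, -78 to 0 °C
Reagents that add atoms: triethylsilyl trifluoromethanesulfonate (TESOTf), CC[Si](CC)(CC)OS(=O)(=O)C(F)(F)F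
Why: Silyl triflate with a hindered pyridine base silylates tertiary alcohols quickly at low temperature (silyl ether formation); the ether masks the only aliphatic hydroxyl for the whole route and leaves with the aryl silyl ethers in the last step.

Step 2
Reactants: 3 2,6-dihydroxy-4-methoxybenzaldehyde
Product: 4 2,6-dihydroxy-3-iodo-4-methoxybenzaldehyde
Conditions: NIS (1.0 equiv), MeCN, 0 °C to rt
Reagents that add atoms: N-iodosuccinimide (NIS), O=C1CCC(=O)N1I
Why: Electrophilic aromatic iodination of a phloroglucinol-type ring; the two open positions are equivalent by symmetry and each is ortho or para to all three oxygens, so one equivalent should give a single mono-iodide, the formyl group and the first iodine slowing a second substitution.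

Step 3
Reactants: 4 2,6-dihydroxy-3-iodo-4-methoxybenzaldehyde; 2 triethyl[(2-methylbut-3-en-2-yl)oxy]silane
Product: 5 2,6-dihydroxy-4-methoxy-3-[(E)-3-methyl-3-(triethylsilyloxy)but-1-en-1-yl]benzaldehyde
Conditions: Pd(OAc)2 (5 mol %), P(o-tol)3 (12 mol %), Et3N, DMF, 90 °C
Reagents that add atoms: none
Why: Mizoroki–Heck reaction; the aryl group adds to the terminal alkene carbon and, because the carbinol carbon has no hydrogen, β-hydride elimination can give only the (E)-styrene. Free phenols are tolerated with an amine base, and the silyl ether keeps the allylic oxygen from closing onto the neighbouring phenol as a chromene.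

Step 4
Reactants: 5 2,6-dihydroxy-4-methoxy-3-[(E)-3-methyl-3-(triethylsilyloxy)but-1-en-1-yl]benzaldehyde
Product: 6 2,6-dihydroxy-4-methoxy-3-[3-methyl-3-(triethylsilyloxy)butyl]benzaldehyde
Conditions: H2 (1 atm), 10% Pd/C, EtOAc, rt, stopped after one equivalent
Reagents that add atoms: none
Why: Heterogeneous catalytic hydrogenation of a disubstituted styrene; the hydrogen-bonded, electron-rich aryl aldehyde and the silyl ether should survive in a neutral aprotic solvent at atmospheric pressure.

Step 5
Reactants: 6 2,6-dihydroxy-4-methoxy-3-[3-methyl-3-(triethylsilyloxy)butyl]benzaldehyde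
Product: 7 2-hydroxy-4-methoxy-6-(methoxymethoxy)-3-[3-methyl-3-(triethylsilyloxy)butyl]benzaldehyde
Conditions: MOMCl (1.05 equiv), i-Pr2NEt, CH2Cl2, 0 °C
Reagents that add atoms: chloromethyl methyl ether (MOMCl), COCCl
Why: O-alkylation of a phenol under kinetic control (acetal formation); the C6 hydroxyl has only a ring hydrogen on its far side, whereas the C2 hydroxyl is buttressed between the formyl group and the chain and held in the stronger hydrogen bond, so one equivalent should go to the C6 oxygen. This is the oxygen that later becomes O1.

Step 6
Reactants: 7 2-hydroxy-4-methoxy-6-(methoxymethoxy)-3-[3-methyl-3-(triethylsilyloxy)butyl]benzaldehyde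
Product: 8 4-methoxy-6-(methoxymethoxy)-3-[3-methyl-3-(triethylsilyloxy)butyl]-2-(triisopropylsilyloxy)benzaldehyde
Conditions: TIPSOTf (1.3 equiv), 2,6-lutidine, CH2Cl2, 0 °C to rt
Reagents that add atoms: triisopropylsilyl trifluoromethanesulfonate (TIPSOTf), CC(C)[Si](C(C)C)(C(C)C)OS(=O)(=O)C(F)(F)F
Why: Silylation of the remaining chelated, hindered phenol needs the triflate; the TIPS group is bulky enough not to migrate to a neighbouring alkoxide in step 7, cannot leave as a cation in step 10, and falls to fluoride at the end.

Step 7
Reactants: 8 4-methoxy-6-(methoxymethoxy)-3-[3-methyl-3-(triethylsilyloxy)butyl]-2-(triisopropylsilyloxy)benzaldehyde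
Product: 9 {2-ethynyl-5-methoxy-3-(methoxymethoxy)-6-[3-methyl-3-(triethylsilyloxy)butyl]phenoxy}triisopropylsilane
Conditions: TMSCHN2 (1.3 equiv), n-BuLi (1.25 equiv), THF, -78 °C; then 8, -78 °C to rt
Reagents that add atoms: (trimethylsilyl)diazomethane, C[Si](C)(C)C=[N+]=[N-]
Why: Colvin rearrangement: the lithiated diazo reagent adds to the aldehyde, Peterson-type loss of lithium trimethylsilanolate gives a diazoalkene, N2 leaves and a 1,2-hydrogen shift in the alkylidene carbene gives the terminal alkyne. Cold aprotic conditions spare the aryl TIPS ether, which methanolic carbonate could cleave next to a formyl group.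

Step 8
Reactants: 10 4-bromo-3-methoxyphenol
Product: 11 (4-bromo-3-methoxyphenoxy)triisopropylsilane
Conditions: TIPSCl, imidazole, DMF, rt
Reagents that add atoms: chlorotriisopropylsilane (TIPSCl), CC(C)[Si](Cl)(C(C)C)C(C)C
Why: Standard silyl chloride/imidazole protection of an unhindered phenol; the free phenoxide would otherwise deactivate the bromide toward oxidative addition in step 9.

Step 9
Reactants: 9 {2-ethynyl-5-methoxy-3-(methoxymethoxy)-6-[3-methyl-3-(triethylsilyloxy)butyl]phenoxy}triisopropylsilane; 11 (4-bromo-3-methoxyphenoxy)triisopropylsilane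
Product: 12 triethyl[(4-{6-methoxy-4-(methoxymethoxy)-3-[(2-methoxy-4-triisopropylsilyloxyphenyl)ethynyl]-2-(triisopropylsilyloxy)phenyl}-2-methylbutan-2-yl)oxy]silane
Conditions: Pd(PhCN)2Cl2 (3 mol %), P(t-Bu)3 (6 mol %), CuI (2 mol %), i-Pr2NH, dioxane, rt to 40 °C
Reagents that add atoms: none
Why: Sonogashira coupling; the bromide is electron-rich and ortho-substituted, so a bulky electron-rich phosphine is used to let zerovalent palladium (formed in the flask from the divalent precatalyst) insert near room temperature, which keeps copper-mediated homocoupling of 9 down. The silyl ethers and the acetal are inert to the amine base.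

Step 10
Reactants: 12 triethyl[(4-{6-methoxy-4-(methoxymethoxy)-3-[(2-methoxy-4-triisopropylsilyloxyphenyl)ethynyl]-2-(triisopropylsilyloxy)phenyl}-2-methylbutan-2-yl)oxy]silane
Product: 13 triethyl({4-[6-methoxy-3-(methoxymethyl)-2-(2-methoxy-4-triisopropylsilyloxyphenyl)-4-(triisopropylsilyloxy)benzofuran-5-yl]-2-methylbutan-2-yl}oxy)silane
Conditions: PtCl2 (5 mol %), 1,5-cyclooctadiene (20 mol %), dry toluene, 30 to 60 °C
Reagents that add atoms: none
Why: PtCl2 (divalent platinum, tempered by 1,5-cyclooctadiene) binds the alkyne of 12 as a π-acid. The acetal oxygen on the carbon that becomes C7a adds anti to the metal at the alkyne carbon attached to ring B, a 5-endo-dig closure that forms O1–C2 and gives a 3-platinated benzofuran oxonium ion. The O–CH2 bond of this ion ionises, and the methoxymethyl cation, an oxocarbenium ion held as a contact ion pair in toluene, is captured by the platinum-bearing C3, forming the C3–CH2 bond and releasing PtCl2. The closest known reaction type is the PtCl2-catalysed carboalkoxylation of ortho-alkynylaryl acetals to 3-(alkoxyalkyl)benzofurans. No stereocentre is formed. The step needs chemoselectivity among three oxygens ortho to the alkyne, and the substrate secures it because only the acetal oxygen can shed its substituent as a stabilised cation, so any addition of the bulky, weakly nucleophilic TIPS-ether oxygen or of the ring-B methoxy oxygen is reversible and unproductive. Regiochemistry is matched, since donor-substituted ring B makes its own alkyne carbon the electrophilic one, and the one-carbon unit can arrive only at C3 because that is where the metal sits. The silyl ether on the side chain removes the one protic nucleophile that could intercept the oxocarbenium ion.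

Step 11
Reactants: 13 triethyl({4-[6-methoxy-3-(methoxymethyl)-2-(2-methoxy-4-triisopropylsilyloxyphenyl)-4-(triisopropylsilyloxy)benzofuran-5-yl]-2-methylbutan-2-yl}oxy)silane
Product: 14 6-methoxy-2-(2-methoxy-4-triisopropylsilyloxyphenyl)-5-[3-methyl-3-(triethylsilyloxy)butyl]-4-(triisopropylsilyloxy)benzofuran-3-carbaldehyde
Conditions: DDQ (1.5 equiv), CH2Cl2–pH 7 phosphate buffer (10:1), 0 °C to rt
Reagents that add atoms: water, O
Why: DDQ oxidation of an electron-rich arylmethyl methyl ether, the reaction type behind oxidative cleavage of p-methoxybenzyl ethers: hydride abstraction from the C3 methylene gives an oxocarbenium ion stabilised by the methoxy oxygen and, through C2, by O1 and ring B; water adds and the hemiacetal collapses to the aldehyde and methanol. The aldehyde is deactivated toward further oxidation, the C5 benzylic methylene has no α-oxygen, and the buffer protects the silyl ethers from the acidic hydroquinone.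

Step 12
Reactants: 14 6-methoxy-2-(2-methoxy-4-triisopropylsilyloxyphenyl)-5-[3-methyl-3-(triethylsilyloxy)butyl]-4-(triisopropylsilyloxy)benzofuran-3-carbaldehyde
Product: 15 4-hydroxy-5-(3-hydroxy-3-methylbutyl)-2-(4-hydroxy-2-methoxyphenyl)-6-methoxybenzofuran-3-carbaldehyde
Conditions: Bu4NF (4 equiv), THF, 0 °C to rt; AcOH quench
Reagents that add atoms: none
Why: Fluoride-mediated desilylation cleaves both aryl TIPS ethers and the tertiary triethylsilyl ether in one operation; the non-acidic medium avoids closure of the C4 hydroxyl onto the tertiary carbinol, and the mild acetic acid quench returns the phenols.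

Compound list
1 | 2-methylbut-3-en-2-ol | CC(C)(O)C=C | starting material
2 | triethyl[(2-methylbut-3-en-2-yl)oxy]silane | CC[Si](CC)(CC)OC(C)(C)C=C | intermediate
3 | 2,6-dihydroxy-4-methoxybenzaldehyde | COc1cc(O)c(C=O)c(O)c1 | starting material
4 | 2,6-dihydroxy-3-iodo-4-methoxybenzaldehyde | COc1cc(O)c(C=O)c(O)c1I | intermediate
5 | 2,6-dihydroxy-4-methoxy-3-[(E)-3-methyl-3-(triethylsilyloxy)but-1-en-1-yl]benzaldehyde | COc1cc(O)c(C=O)c(O)c1/C=C/C(C)(C)O[Si](CC)(CC)CC | intermediate
6 | 2,6-dihydroxy-4-methoxy-3-[3-methyl-3-(triethylsilyloxy)butyl]benzaldehyde | COc1cc(O)c(C=O)c(O)c1CCC(C)(C)O[Si](CC)(CC)CC | intermediate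
7 | 2-hydroxy-4-methoxy-6-(methoxymethoxy)-3-[3-methyl-3-(triethylsilyloxy)butyl]benzaldehyde | COCOc1cc(OC)c(CCC(C)(C)O[Si](CC)(CC)CC)c(O)c1C=O | intermediate
8 | 4-methoxy-6-(methoxymethoxy)-3-[3-methyl-3-(triethylsilyloxy)butyl]-2-(triisopropylsilyloxy)benzaldehyde | COCOc1cc(OC)c(CCC(C)(C)O[Si](CC)(CC)CC)c(O[Si](C(C)C)(C(C)C)C(C)C)c1C=O | intermediate
9 | {2-ethynyl-5-methoxy-3-(methoxymethoxy)-6-[3-methyl-3-(triethylsilyloxy)butyl]phenoxy}triisopropylsilane | COCOc1cc(OC)c(CCC(C)(C)O[Si](CC)(CC)CC)c(O[Si](C(C)C)(C(C)C)C(C)C)c1C#C | intermediate
10 | 4-bromo-3-methoxyphenol | COc1cc(O)ccc1Br | starting material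
11 | (4-bromo-3-methoxyphenoxy)triisopropylsilane | COc1cc(O[Si](C(C)C)(C(C)C)C(C)C)ccc1Br | intermediate
12 | triethyl[(4-{6-methoxy-4-(methoxymethoxy)-3-[(2-methoxy-4-triisopropylsilyloxyphenyl)ethynyl]-2-(triisopropylsilyloxy)phenyl}-2-methylbutan-2-yl)oxy]silane | COCOc1cc(OC)c(CCC(C)(C)O[Si](CC)(CC)CC)c(O[Si](C(C)C)(C(C)C)C(C)C)c1C#Cc1ccc(O[Si](C(C)C)(C(C)C)C(C)C)cc1OC | intermediate
13 | triethyl({4-[6-methoxy-3-(methoxymethyl)-2-(2-methoxy-4-triisopropylsilyloxyphenyl)-4-(triisopropylsilyloxy)benzofuran-5-yl]-2-methylbutan-2-yl}oxy)silane | COCc1c(-c2ccc(O[Si](C(C)C)(C(C)C)C(C)C)cc2OC)oc2cc(OC)c(CCC(C)(C)O[Si](CC)(CC)CC)c(O[Si](C(C)C)(C(C)C)C(C)C)c12 | intermediate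
14 | 6-methoxy-2-(2-methoxy-4-triisopropylsilyloxyphenyl)-5-[3-methyl-3-(triethylsilyloxy)butyl]-4-(triisopropylsilyloxy)benzofuran-3-carbaldehyde | O=Cc1c(-c2ccc(O[Si](C(C)C)(C(C)C)C(C)C)cc2OC)oc2cc(OC)c(CCC(C)(C)O[Si](CC)(CC)CC)c(O[Si](C(C)C)(C(C)C)C(C)C)c12 | intermediate
15 | 4-hydroxy-5-(3-hydroxy-3-methylbutyl)-2-(4-hydroxy-2-methoxyphenyl)-6-methoxybenzofuran-3-carbaldehyde | COc1cc(O)ccc1-c1oc2cc(OC)c(CCC(C)(C)O)c(O)c2c1C=O | target

Total step count: 12. Longest linear sequence: 10 steps (3 to 15 through steps 2–7 and 9–12); steps 1 and 8 are one-step side branches.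

Steps least certain to work

Step 10 (key step). The likely failure is stalling or diversion of the cycloisomerisation: the di-ortho-substituted tolane may bind platinum slowly, and the migrating cation may be lost to adventitious water, which would leave C3 unsubstituted. The fallback replaces acetal transfer by halocyclisation and sets out from 12. The acetal is removed with TMSOTf and 2,2'-bipyridyl in CH2Cl2 at 0 °C followed by water, giving 5-methoxy-2-[(2-methoxy-4-triisopropylsilyloxyphenyl)ethynyl]-4-[3-methyl-3-(triethylsilyloxy)butyl]-3-(triisopropylsilyloxy)phenol F1. Iodocyclisation of the free phenol (I2, NaHCO3, MeCN, rt; 5-endo-dig, the phenol far outpacing the ring-B methyl ether) gives 3-iodo-6-methoxy-2-(2-methoxy-4-triisopropylsilyloxyphenyl)-5-[3-methyl-3-(triethylsilyloxy)butyl]-4-(triisopropylsilyloxy)benzofuran F2. Iodine–magnesium exchange with i-PrMgCl·LiCl in THF at -40 °C (the magnesium species resists the ring opening that the lithium species undergoes) and a DMF quench return to the route at 14.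

Step 5. The risk is loss of regiocontrol in the acetalisation, with alkylation of the hindered phenol or of both. The fallback moves differentiation ahead of chain introduction and sets out from 3. Mono-alkylation of the symmetric diol (MOMCl, i-Pr2NEt, CH2Cl2, 0 °C) gives 2-hydroxy-4-methoxy-6-(methoxymethoxy)benzaldehyde F3. Iodination ortho to the chelated free phenol (BnMe3N·ICl2, NaHCO3, CH2Cl2–MeOH) gives 2-hydroxy-3-iodo-4-methoxy-6-(methoxymethoxy)benzaldehyde F4. Heck coupling with 2 under the conditions of step 3 gives 2-hydroxy-4-methoxy-6-(methoxymethoxy)-3-[(E)-3-methyl-3-(triethylsilyloxy)but-1-en-1-yl]benzaldehyde F5, and hydrogenation as in step 4 returns to the route at 7.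

Step 7. The risks are slow addition to the doubly ortho-substituted aldehyde and transfer of the TIPS group from the phenolic oxygen to the newly formed alkoxide before elimination. The fallback is a two-stage olefination–rearrangement that sets out from 8. Ramirez olefination (CBr4, PPh3, Et3N, CH2Cl2, 0 °C) gives {2-(2,2-dibromoethenyl)-5-methoxy-3-(methoxymethoxy)-6-[3-methyl-3-(triethylsilyloxy)butyl]phenoxy}triisopropylsilane F6. Treatment with n-BuLi (2.1 equiv, THF, -78 °C; Fritsch–Buttenberg–Wiechell rearrangement, then protonation) returns to the route at 9.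

Step 9. The risk is slow oxidative addition into the electron-rich, ortho-substituted bromide, which lets oxidative dimerisation of the alkyne take over. The fallback changes the electrophile and sets out from 11. Copper-catalysed halogen exchange (CuI, NaI, trans-N,N'-dimethylcyclohexane-1,2-diamine, dioxane, 110 °C) gives (4-iodo-3-methoxyphenoxy)triisopropylsilane F7. This should couple with 9 at room temperature under PdCl2(PPh3)2, CuI, Et3N in THF and return to the route at 12.

Step 11. The risks are single-electron over-oxidation of the very electron-rich nucleus, hydride abstraction at the C5 benzylic methylene, or acid-induced loss of silyl groups. The fallback separates substitution from oxidation and sets out from 13. Acid-catalysed solvolysis of the activated heteroarylmethyl ether (pyridinium p-toluenesulfonate, THF–H2O, dilute, rt) gives [6-methoxy-2-(2-methoxy-4-triisopropylsilyloxyphenyl)-5-[3-methyl-3-(triethylsilyloxy)butyl]-4-(triisopropylsilyloxy)benzofuran-3-yl]methanol F8. Oxidation with MnO2 in CH2Cl2 returns to the route at 14.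

Further compounds
F1 | step 10 | 5-methoxy-2-[(2-methoxy-4-triisopropylsilyloxyphenyl)ethynyl]-4-[3-methyl-3-(triethylsilyloxy)butyl]-3-(triisopropylsilyloxy)phenol | Oc1cc(OC)c(CCC(C)(C)O[Si](CC)(CC)CC)c(O[Si](C(C)C)(C(C)C)C(C)C)c1C#Cc1ccc(O[Si](C(C)C)(C(C)C)C(C)C)cc1OC
F2 | step 10 | 3-iodo-6-methoxy-2-(2-methoxy-4-triisopropylsilyloxyphenyl)-5-[3-methyl-3-(triethylsilyloxy)butyl]-4-(triisopropylsilyloxy)benzofuran | COc1cc2oc(-c3ccc(O[Si](C(C)C)(C(C)C)C(C)C)cc3OC)c(I)c2c(O[Si](C(C)C)(C(C)C)C(C)C)c1CCC(C)(C)O[Si](CC)(CC)CC
F3 | step 5 | 2-hydroxy-4-methoxy-6-(methoxymethoxy)benzaldehyde | COCOc1cc(OC)cc(O)c1C=O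
F4 | step 5 | 2-hydroxy-3-iodo-4-methoxy-6-(methoxymethoxy)benzaldehyde | COCOc1cc(OC)c(I)c(O)c1C=O
F5 | step 5 | 2-hydroxy-4-methoxy-6-(methoxymethoxy)-3-[(E)-3-methyl-3-(triethylsilyloxy)but-1-en-1-yl]benzaldehyde | COCOc1cc(OC)c(/C=C/C(C)(C)O[Si](CC)(CC)CC)c(O)c1C=O
F6 | step 7 | {2-(2,2-dibromoethenyl)-5-methoxy-3-(methoxymethoxy)-6-[3-methyl-3-(triethylsilyloxy)butyl]phenoxy}triisopropylsilane | COCOc1cc(OC)c(CCC(C)(C)O[Si](CC)(CC)CC)c(O[Si](C(C)C)(C(C)C)C(C)C)c1C=C(Br)Br
F7 | step 9 | (4-iodo-3-methoxyphenoxy)triisopropylsilane | COc1cc(O[Si](C(C)C)(C(C)C)C(C)C)ccc1I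
F8 | step 11 | [6-methoxy-2-(2-methoxy-4-triisopropylsilyloxyphenyl)-5-[3-methyl-3-(triethylsilyloxy)butyl]-4-(triisopropylsilyloxy)benzofuran-3-yl]methanol | OCc1c(-c2ccc(O[Si](C(C)C)(C(C)C)C(C)C)cc2OC)oc2cc(OC)c(CCC(C)(C)O[Si](CC)(CC)CC)c(O[Si](C(C)C)(C(C)C)C(C)C)c12
A1 | alternative 1 | 2-(4-benzyloxy-2-methoxyphenyl)-3-(dimethoxymethyl)-6-methoxy-5-[3-methyl-3-(triethylsilyloxy)butyl]benzofuran-4-ol | COc1cc(OCc2ccccc2)ccc1-c1oc2cc(OC)c(CCC(C)(C)O[Si](CC)(CC)CC)c(O)c2c1C(OC)OC
A2 | alternative 1 | 1-[5-(4-benzyloxy-2-methoxyphenyl)-4-(dimethoxymethyl)furan-2-yl]-2-diazoethan-1-one | COc1cc(OCc2ccccc2)ccc1-c1oc(C(=O)C=[N+]=[N-])cc1C(OC)OC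
A3 | alternative 1 | triethyl[(6-methoxy-2-methylhex-5-yn-2-yl)oxy]silane | COC#CCCC(C)(C)O[Si](CC)(CC)CC
A4 | alternative 2 | ethyl 4-benzyloxy-2-(4-benzyloxy-2-methoxyphenyl)-6-methoxy-5-[3-methyl-3-(triethylsilyloxy)butyl]benzofuran-3-carboxylate | CCOC(=O)c1c(-c2ccc(OCc3ccccc3)cc2OC)oc2cc(OC)c(CCC(C)(C)O[Si](CC)(CC)CC)c(OCc3ccccc3)c12
A5 | alternative 2 | 3-benzyloxy-5-methoxy-4-[3-methyl-3-(triethylsilyloxy)butyl]-2-(trimethylsilyl)phenyl trifluoromethanesulfonate | COc1cc(OS(=O)(=O)C(F)(F)F)c([Si](C)(C)C)c(OCc2ccccc2)c1CCC(C)(C)O[Si](CC)(CC)CC
A6 | alternative 2 | phenyliodonium ylide of ethyl 3-(4-benzyloxy-2-methoxyphenyl)-3-oxopropanoate | CCOC(=O)[C-]([I+]c1ccccc1)C(=O)c1ccc(OCc2ccccc2)cc1OC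
A7 | alternative 3 | methyl cis-6-methoxy-2-(2-methoxy-4-triisopropylsilyloxyphenyl)-5-[3-methyl-3-(triethylsilyloxy)butyl]-4-(triisopropylsilyloxy)-2,3-dihydrobenzofuran-3-carboxylate (racemic, one enantiomer drawn) | COC(=O)[C@@H]1[C@H](c2ccc(O[Si](C(C)C)(C(C)C)C(C)C)cc2OC)Oc2cc(OC)c(CCC(C)(C)O[Si](CC)(CC)CC)c(O[Si](C(C)C)(C(C)C)C(C)C)c21
A8 | alternative 3 | methyl 2-diazo-2-{4-methoxy-2-[(2-methoxy-4-triisopropylsilyloxyphenyl)methoxy]-5-[3-methyl-3-(triethylsilyloxy)butyl]-6-(triisopropylsilyloxy)phenyl}acetate | COC(=O)C(=[N+]=[N-])c1c(OCc2ccc(O[Si](C(C)C)(C(C)C)C(C)C)cc2OC)cc(OC)c(CCC(C)(C)O[Si](CC)(CC)CC)c1O[Si](C(C)C)(C(C)C)C(C)C
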